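- The closed, stirred vessel took starting material and protic impurity, and I kept one ledger for it: where each mole charged ended up.

| flask | starting material | protic impurity | temperature | remark | time |
|---|---|---|---|---|---|
| Monday's | 0.055 M | 0.055 M | 98 °C | run made earlier |  |
| Tuesday's | 0.083 M | 0.055 M | 125 °C | run made earlier |  |
| Wednesday's | 0.11 M | 0.028 M | 98 °C | run made earlier |  |
| elm | 0.11 M | 0.0550 M | 110 °C |  | 6.0 h |
| oak | 0.11 M | 0.0550 M | 135 °C |  | 6.0 h |
| birch | 0.11 M | 0.0550 M | 85 °C |  | 6.0 h |

Monday's run (percent of the starting material charged)

| time / h | target / % |
|---|---|
| 1.33 | 10.1 |
| 2.50 | 15.1 |
| 4.00 | 19.4 |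
| 5.00 | 21.3 |
| 8.00 | 24.0 |

Tuesday's run (percent of the starting material charged)

| time / min | target / % |
|---|---|
| 8.00 | 15.4 |
| 15.0 | 24.0 |
| 25.0 | 32.2 |
| 40.0 | 39.2 |
| 60.0 | 42.4 |
| 120 | 41.6 |

Wednesday's run (percent of the starting material charged)

| time / h | target / % |
|---|---|
| 0.417 | 3.6 |
| 0.833 | 7.8 |
| 2.00 | 15.8 |
| 4.00 | 27.8 |
| 8.00 | 42.5 |

(scatter of a reading: 0.3 percentage points)



- the flask that comes out highest in amount of target, in percent of the starting material charged, or "all alike" when all lie within 1.5 percentage points (elm / oak / birch / all alike)
- target at the end, in percent of the starting material charged, elm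
- target at the end, in percent of the starting material charged, oak
- target at the end, in percent of the starting material charged, birch

- First entry, the loss. Monday's run had equal charges and was slowing at 24.0%. Wednesday's had more starting material and less protic impurity, and it was still climbing at 42.5%, higher at the same time. I read this as protic impurity consuming starting material, one for one, to a product I could not see.
- Second entry, the bound. I carried 50.0% for elm. This is the free share: the part of the charged starting material left over if each mole of protic impurity, the limiting reagent of that loss, took one mole of starting material, so one minus the ratio of charged [protic impurity] to charged [starting material].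
- The free share is a floor, not a ceiling, on what escapes quenching. Tuesday's free share was 33.7%, yet its target read 42.4%, above it. So the making of target can also take starting material that protic impurity might have consumed.
- Third entry, the later fate of target. Tuesday's reading fell from 42.4% to 41.6%, a drop of 0.8 percentage points against a scatter of 0.3 points. I booked this as a possible loss of target.
- The forecast chose elm: elm 43%, oak 33%, birch 10%. Its ground for oak was this: “Tuesday's late fall hints that target decays”.
- The flasks gave elm 43.9%, oak 14.6% and birch 9.99%, so elm came out highest. The forecast for oak stood 18 points too high.

    starting material → target (k = 1.00 × 10⁻⁴ /s, Ea = 123 kJ/mol)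
    target → over-reaction product (k = 6.40 × 10⁻⁶ /s, Ea = 122 kJ/mol)
    starting material + protic impurity → quenched substrate (k = 0.00560 /M/s, Ea = 84.0 kJ/mol)
    (constants at 110 °C)

- Oak, charged like elm, held 44.4% over-reaction product at 6.00 h, and its target had fallen to half of its value at 3.00 h. Elm had not come to rest. Left ten times as long, its quenched substrate moved from 47.5% to 48.0%, while target fell to 13.7%. Target plus over-reaction product then made 52.0%, above the free share of 50.0%. Birch, charged the same, had not come to rest either: at 60.0 h it held 37.6% target, 49.8% quenched substrate and 0.304% of its protic impurity charge.

All runs were generated by integration from invented constants; the scatter is artificial.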